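**Retrosynthetic overview**

1. The target is numbered as a 2,3,3a,6,7,7a-hexahydro-1H-indene (ring A = cyclohexene C3a/C4–C7/C7a, ring B = cyclopentane C1–C3/C3a/C7a; these locants are used for all bicyclic compounds). Late disconnections: acid ← ethyl ester; C4–CH3 ← enol triflate of a C4 ketone; propenoate arm ← Wittig reaction of a C7 aldehyde.
2. Enabling feature: the ring-fusion bond C3a–C7a lies α,β to C4. With C4 carried as a ketone, C7a and C3a are the β- and α-carbons of a cyclohex-2-enone, and the C1–C2–C3 bridge of ring B (methyl on C1 and C3, nothing on C2) maps onto an enantiopure 1,3-dimethylallenylsilane.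
3. Key disconnection: ring B is annulated onto ring A by forming C1–C7a and C3–C3a in one (trimethylsilyl)cyclopentene annulation. C7a is set by attack anti to the C6 phenyl group, C1 by the allene axis.
4. C3 and C3a are then set together by hydroxyl-directed hydrogenation of the C3=C3a enone from the face of the C7 hydroxymethyl group, which gives the trans ring fusion.
5. Ring order: ring A first (enantioselective Diels–Alder reaction of (E)-2-ethylcinnamaldehyde with an aminosiloxydiene, fixing C6 and C7), then ring B in the key step.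

Key step: step 7

Remark: the (R,R)-diol catalyst of step 2 is assumed, by analogy with α-alkylacroleins, to give the (1S,6S) cycloadduct; if the sense proves opposite, the (S,S)-diol is used.

**Step 1**
Reactants: 1 benzaldehyde; 2 butanal
Product: 4 (2E)-2-ethyl-3-phenylprop-2-enal, via aldol adduct 3 (not isolated)
Conditions: NaOH (10% aq.), EtOH, 0 °C to rt, slow addition of 2
Reagents that add atoms: none
Why: Claisen–Schmidt (crossed aldol) condensation of the butanal enolate with non-enolisable benzaldehyde and E1cB loss of water should give the E-enal (phenyl trans to formyl, hence cis to ethyl) without any stereocentre.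

**Step 2**
Reactants: 4 (2E)-2-ethyl-3-phenylprop-2-enal; 5 (1E)-3-{[tert-butyl(dimethyl)silyl]oxy}-N,N-dimethylbuta-1,3-dien-1-amine
Product: 7 [(1S,2R,6S)-4-{[tert-butyl(dimethyl)silyl]oxy}-2-(dimethylamino)-1-ethyl-6-phenylcyclohex-3-en-1-yl]methanol, via cycloadduct aldehyde 6 (not isolated)
Conditions: (4R,5R)-2,2-dimethyl-α,α,α′,α′-tetra(naphth-1-yl)-1,3-dioxolane-4,5-dimethanol (20 mol%), toluene, −40 °C; then LiAlH4, Et2O, −78 °C
Reagents that add atoms: none
Why: In this hydrogen-bond-catalysed endo Diels–Alder reaction the CH2 terminus of the aminosiloxydiene bonds to the β-carbon of the diol-activated enal (siloxy carbon para to the new quaternary carbon), suprafacial addition to the E-enal fixes ethyl cis to phenyl, the chiral diol selects the enal face and so the absolute configuration at C1/C6, and hydride reduction in the same pot secures the aldehyde as the alcohol.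

**Step 3**
Reactants: 7 cycloadduct alcohol
Product: 9 (4R,5S)-4-ethyl-4-(hydroxymethyl)-5-phenylcyclohex-2-en-1-one, via β-amino ketone 8 (not isolated)
Conditions: HF (48% aq.), MeCN, 0 °C to rt
Reagents that add atoms: none
Why: Acidic cleavage of the silyl enol ether followed by E1cB β-elimination of dimethylamine should unveil the cyclohexenone, while the two non-enolisable stereocentres are retained.

**Step 4**
Reactants: 9 enone alcohol
Product: 10 (4R,5S)-4-({[tert-butyl(dimethyl)silyl]oxy}methyl)-4-ethyl-5-phenylcyclohex-2-en-1-one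
Conditions: TBSCl, imidazole, DMF, rt
Reagents that add atoms: tert-butyldimethylsilyl chloride, CC(C)(C)[Si](C)(C)Cl
Why: Routine O-silylation masks the hydroxyl group against TiCl4 in the annulation and touches no stereocentre.

**Step 5**
Reactants: 11 (2S)-4-(trimethylsilyl)but-3-yn-2-ol
Product: 12 (2S)-4-(trimethylsilyl)but-3-yn-2-yl methanesulfonate
Conditions: MsCl, Et3N, CH2Cl2, −78 to 0 °C
Reagents that add atoms: methanesulfonyl chloride, CS(=O)(=O)Cl
Why: O-Sulfonylation leaves the C–O bond and thus the configuration untouched and installs the leaving group for the SN2′ step.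

**Step 6**
Reactants: 12 propargylic mesylate
Product: 13 (aS)-trimethyl(penta-2,3-dien-2-yl)silane
Conditions: MeMgCl, CuBr, LiBr, THF, −78 to −30 °C
Reagents that add atoms: methylmagnesium chloride, C[Mg]Cl
Why: anti-SN2′ substitution of the propargylic mesylate by methylcopper at the silyl-bearing alkyne carbon should convert the (S) carbinol centre into the (aS) allene axis (central-to-axial chirality transfer).

**Step 7**
Reactants: 10 enone silyl ether; 13 (aS)-allenylsilane
Product: 14 (1S,3aR,6S,7R,7aS)-7-({[tert-butyl(dimethyl)silyl]oxy}methyl)-7-ethyl-1,3-dimethyl-6-phenyl-2-(trimethylsilyl)-1,3a,5,6,7,7a-hexahydro-4H-inden-4-one (cis-fused)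
Conditions: TiCl4 (1.5 equiv), CH2Cl2, −78 °C, 13 (1.5 equiv)
Reagents that add atoms: none
Why: TiCl4 activates enone 10 and the CH(CH3) terminus of allene 13 attacks the β-carbon C7a anti to the C–Si bond (SE2′) to give a β-silyl-stabilised vinyl cation; a 1,2-silyl shift moves the charge to the methyl-bearing carbon, which the titanium enolate captures at C3a, so C1–C7a and C3–C3a form in one operation and silicon ends on C2. The closest known reaction is the Danheiser (trimethylsilyl)cyclopentene annulation of allenylsilanes, including 1,3-disubstituted ones, with cyclic enones. Ring B closes by 5-endo-dig attack of the enolate carbon (enolexo) on the linear vinyl cation from the face that already carries the tether, hence the cis ring fusion. C7a is set by axial attack on the half-chair with equatorial phenyl, anti to the C6 phenyl and to the axial C7 ethyl group; C1 is set by transfer of the allene's axial chirality (attack anti to silicon); C3a follows from the cis closure and is deliberately erased in step 8. The step needs annulation to win over desilylation of the vinyl cation (simple propargylation), which the methyl group on the silyl-bearing allene carbon and TiCl4 at −78 °C favour, and it needs β-regiochemistry and π-facial control, which the enone polarity and the C6/C7 substituents supply.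

**Step 8**
Reactants: 14 annulation product
Product: 16 (1R,6S,7S,7aS)-7-ethyl-7-(hydroxymethyl)-1,3-dimethyl-6-phenyl-1,2,5,6,7,7a-hexahydro-4H-inden-4-one, via deconjugated keto alcohol 15 (not isolated)
Conditions: p-TsOH·H2O (0.3 equiv), MeCN–H2O (10:1), 70 °C
Reagents that add atoms: none
Why: Acid should protodesilylate the vinylsilane through the tertiary β-silyl cation, cleave the primary silyl ether and, by enolisation toward C3a and γ-protonation at C2, move the alkene into conjugation (C3=C3a), which erases the C3a centre while the non-acidic C1, C6, C7 and C7a centres persist.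

**Step 9**
Reactants: 16 conjugated enone alcohol
Product: 17 (1R,3R,3aR,6S,7R,7aR)-7-ethyl-7-(hydroxymethyl)-1,3-dimethyl-6-phenyloctahydro-4H-inden-4-one (trans-fused)
Conditions: H2 (10 bar), [Ir(cod)(PCy3)(py)]PF6 (10 mol%), CH2Cl2, rt
Reagents that add atoms: none
Why: In this hydroxyl-directed homogeneous hydrogenation the cationic iridium centre, bound to the C7 hydroxymethyl group (axial and 1,3-syn to C3a in the chair enforced by the planar cyclopentene), should deliver both hydrogens syn to the C3=C3a alkene from that face, which sets C3 (methyl trans to the C1 methyl) and C3a (hydrogen trans to H7a, trans ring fusion) at once.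

**Step 10**
Reactants: 17 keto alcohol
Product: 18 (1R,3R,3aR,6S,7R,7aR)-7-ethyl-1,3-dimethyl-4-oxo-6-phenyloctahydro-1H-indene-7-carbaldehyde
Conditions: Dess–Martin periodinane, NaHCO3, CH2Cl2, 0 °C to rt
Reagents that add atoms: none
Why: Buffered hypervalent-iodine oxidation of the neopentyl primary alcohol gives a non-enolisable aldehyde under conditions too mild to enolise the ketone at C3a.

**Step 11**
Reactants: 18 keto aldehyde; 19 ethyl 2-(triphenyl-λ5-phosphanylidene)propanoate
Product: 20 ethyl (2E)-3-[(1R,3R,3aR,6S,7S,7aR)-7-ethyl-1,3-dimethyl-4-oxo-6-phenyloctahydro-1H-inden-7-yl]-2-methylprop-2-enoate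
Conditions: toluene, 90 °C
Reagents that add atoms: none
Why: The Wittig reaction of the stabilised ylide is aldehyde-selective over the ketone and E-selective (ester trans to the quaternary carbon), and the ylide is too weak a base to epimerise C3a.

**Step 12**
Reactants: 20 keto enoate
Product: 22 ethyl (2E)-3-[(1R,3R,3aR,6S,7S,7aR)-7-ethyl-1,3-dimethyl-6-phenyl-4-{[(trifluoromethyl)sulfonyl]oxy}-2,3,3a,6,7,7a-hexahydro-1H-inden-7-yl]-2-methylprop-2-enoate, via potassium enolate 21 (not isolated)
Conditions: KN(SiMe3)2, THF, −78 °C; then PhNTf2, −78 to 0 °C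
Reagents that add atoms: N-phenylbis(trifluoromethanesulfonimide), O=S(=O)(N(c1ccccc1)S(=O)(=O)C(F)(F)F)C(F)(F)F
Why: Kinetic deprotonation at the less hindered C5 methylene (not at the tertiary C3a–H) and O-triflation of the enolate fix the C4=C5 alkene position and leave C3a untouched.

**Step 13**
Reactants: 22 enol triflate
Product: 23 ethyl (2E)-3-[(1R,3R,3aR,6S,7S,7aR)-7-ethyl-1,3,4-trimethyl-6-phenyl-2,3,3a,6,7,7a-hexahydro-1H-inden-7-yl]-2-methylprop-2-enoate
Conditions: MeZnCl, Pd(PPh3)4 (5 mol%), THF, 50 °C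
Reagents that add atoms: methylzinc chloride, C[Zn]Cl
Why: Negishi coupling of the alkenyl triflate with the methylzinc reagent replaces the triflate by methyl with retention of the alkene position and tolerates the ester.

**Step 14**
Reactants: 23 ethyl ester
Product: 25 (2E)-3-[(1R,3R,3aR,6S,7S,7aR)-7-ethyl-1,3,4-trimethyl-6-phenyl-2,3,3a,6,7,7a-hexahydro-1H-inden-7-yl]-2-methylprop-2-enoic acid, via lithium carboxylate 24 (not isolated)
Conditions: LiOH, THF–MeOH–H2O, 50 °C; then 1 M HCl
Reagents that add atoms: lithium hydroxide, [Li+].[OH-]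
Why: Saponification of the ethyl ester and acidification should give the acid without touching the alkenes or any stereocentre.

**Compound list**

1 | benzaldehyde | O=Cc1ccccc1 | starting material
2 | butanal | CCCC=O | starting material
3 | 2-ethyl-3-hydroxy-3-phenylpropanal (aldol adduct, mixture of diastereomers) | CCC(C=O)C(O)c1ccccc1 | intermediate
4 | (2E)-2-ethyl-3-phenylprop-2-enal | CC/C(C=O)=C\c1ccccc1 | intermediate
5 | (1E)-3-{[tert-butyl(dimethyl)silyl]oxy}-N,N-dimethylbuta-1,3-dien-1-amine | CN(C)/C=C/C(=C)O[Si](C)(C)C(C)(C)C | starting material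
6 | (1S,2R,6S)-4-{[tert-butyl(dimethyl)silyl]oxy}-2-(dimethylamino)-1-ethyl-6-phenylcyclohex-3-ene-1-carbaldehyde (ethyl cis to phenyl, amine cis to formyl) | CC[C@@]1(C=O)[C@H](N(C)C)C=C(O[Si](C)(C)C(C)(C)C)C[C@H]1c1ccccc1 | intermediate
7 | [(1S,2R,6S)-4-{[tert-butyl(dimethyl)silyl]oxy}-2-(dimethylamino)-1-ethyl-6-phenylcyclohex-3-en-1-yl]methanol | CC[C@@]1(CO)[C@H](N(C)C)C=C(O[Si](C)(C)C(C)(C)C)C[C@H]1c1ccccc1 | intermediate
8 | (3R,4S,5S)-3-(dimethylamino)-4-ethyl-4-(hydroxymethyl)-5-phenylcyclohexan-1-one | CC[C@@]1(CO)[C@H](N(C)C)CC(=O)C[C@H]1c1ccccc1 | intermediate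
9 | (4R,5S)-4-ethyl-4-(hydroxymethyl)-5-phenylcyclohex-2-en-1-one | CC[C@@]1(CO)C=CC(=O)C[C@H]1c1ccccc1 | intermediate
10 | (4R,5S)-4-({[tert-butyl(dimethyl)silyl]oxy}methyl)-4-ethyl-5-phenylcyclohex-2-en-1-one | CC[C@@]1(CO[Si](C)(C)C(C)(C)C)C=CC(=O)C[C@H]1c1ccccc1 | intermediate
11 | (2S)-4-(trimethylsilyl)but-3-yn-2-ol | C[C@H](O)C#C[Si](C)(C)C | starting material
12 | (2S)-4-(trimethylsilyl)but-3-yn-2-yl methanesulfonate | C[C@H](OS(C)(=O)=O)C#C[Si](C)(C)C | intermediate
13 | (aS)-trimethyl(penta-2,3-dien-2-yl)silane | C[Si](C)(C)C(C)=[C@@]=C([H])C | intermediate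
14 | (1S,3aR,6S,7R,7aS)-7-({[tert-butyl(dimethyl)silyl]oxy}methyl)-7-ethyl-1,3-dimethyl-6-phenyl-2-(trimethylsilyl)-1,3a,5,6,7,7a-hexahydro-4H-inden-4-one (cis-fused) | CC[C@@]1(CO[Si](C)(C)C(C)(C)C)[C@H]2[C@@H](C(=O)C[C@H]1c1ccccc1)C(C)=C([Si](C)(C)C)[C@H]2C | intermediate
15 | (1R,3aR,6S,7R,7aR)-7-ethyl-7-(hydroxymethyl)-1,3-dimethyl-6-phenyl-1,3a,5,6,7,7a-hexahydro-4H-inden-4-one (cis-fused, C2=C3) | CC[C@@]1(CO)[C@H]2[C@@H](C(=O)C[C@H]1c1ccccc1)C(C)=C[C@H]2C | intermediate
16 | (1R,6S,7S,7aS)-7-ethyl-7-(hydroxymethyl)-1,3-dimethyl-6-phenyl-1,2,5,6,7,7a-hexahydro-4H-inden-4-one (C3=C3a) | CC[C@@]1(CO)[C@H]2C(C(=O)C[C@H]1c1ccccc1)=C(C)C[C@H]2C | intermediate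
17 | (1R,3R,3aR,6S,7R,7aR)-7-ethyl-7-(hydroxymethyl)-1,3-dimethyl-6-phenyloctahydro-4H-inden-4-one (trans-fused) | CC[C@@]1(CO)[C@H]2[C@H](C(=O)C[C@H]1c1ccccc1)[C@H](C)C[C@H]2C | intermediate
18 | (1R,3R,3aR,6S,7R,7aR)-7-ethyl-1,3-dimethyl-4-oxo-6-phenyloctahydro-1H-indene-7-carbaldehyde | CC[C@@]1(C=O)[C@H]2[C@H](C(=O)C[C@H]1c1ccccc1)[C@H](C)C[C@H]2C | intermediate
19 | ethyl 2-(triphenyl-λ5-phosphanylidene)propanoate | CCOC(=O)C(C)=P(c1ccccc1)(c1ccccc1)c1ccccc1 | starting material
20 | ethyl (2E)-3-[(1R,3R,3aR,6S,7S,7aR)-7-ethyl-1,3-dimethyl-4-oxo-6-phenyloctahydro-1H-inden-7-yl]-2-methylprop-2-enoate | CC[C@@]1(/C=C(\C)C(=O)OCC)[C@H]2[C@H](C(=O)C[C@H]1c1ccccc1)[C@H](C)C[C@H]2C | intermediate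
21 | potassium C4=C5 enolate of 20 | CC[C@@]1(/C=C(\C)C(=O)OCC)[C@H]2[C@H](C([O-])=C[C@H]1c1ccccc1)[C@H](C)C[C@H]2C.[K+] | intermediate
22 | ethyl (2E)-3-[(1R,3R,3aR,6S,7S,7aR)-7-ethyl-1,3-dimethyl-6-phenyl-4-{[(trifluoromethyl)sulfonyl]oxy}-2,3,3a,6,7,7a-hexahydro-1H-inden-7-yl]-2-methylprop-2-enoate | CC[C@@]1(/C=C(\C)C(=O)OCC)[C@H]2[C@H](C(OS(=O)(=O)C(F)(F)F)=C[C@H]1c1ccccc1)[C@H](C)C[C@H]2C | intermediate
23 | ethyl (2E)-3-[(1R,3R,3aR,6S,7S,7aR)-7-ethyl-1,3,4-trimethyl-6-phenyl-2,3,3a,6,7,7a-hexahydro-1H-inden-7-yl]-2-methylprop-2-enoate | CC[C@@]1(/C=C(\C)C(=O)OCC)[C@H]2[C@H](C(C)=C[C@H]1c1ccccc1)[C@H](C)C[C@H]2C | intermediate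
24 | lithium salt of the target | CC[C@@]1(/C=C(\C)C(=O)[O-])[C@H]2[C@H](C(C)=C[C@H]1c1ccccc1)[C@H](C)C[C@H]2C.[Li+] | intermediate
25 | (2E)-3-[(1R,3R,3aR,6S,7S,7aR)-7-ethyl-1,3,4-trimethyl-6-phenyl-2,3,3a,6,7,7a-hexahydro-1H-inden-7-yl]-2-methylprop-2-enoic acid | CC[C@@]1(/C=C(\C)C(=O)O)[C@H]2[C@H](C(C)=C[C@H]1c1ccccc1)[C@H](C)C[C@H]2C | target

**Totals**

Total step count: 14.
Longest linear sequence: 12 steps (steps 1–4, then 7–14); steps 5–6 make the allene separately.

**Steps most likely to fail**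

1. Step 7. The β-silyl vinyl cation may lose its silyl group before the enolate closes the ring (conjugate propargylation only), attack at the neopentyl-type β-carbon may be slow, or the silyl ether may be cleaved by the Lewis acid. The fallback separates the two bond formations; it sets out from 10 (with 13) and comes back at 16. Hosomi–Sakurai-type conjugate propargylation with enolate trapping (13, Me3SiCl, InCl3 cat., CH2Cl2, −78 °C to rt) should give the regiodefined trimethylsilyl enol ether of the 3-(pent-3-yn-2-yl) ketone, tert-butyl{[(1R,2R,6S)-1-ethyl-2-[(2S)-pent-3-yn-2-yl]-6-phenyl-4-[(trimethylsilyl)oxy]cyclohex-3-en-1-yl]methoxy}dimethylsilane F1, with C7a and C1 set as in step 7. A Conia-ene-type 5-endo-dig carbocyclisation of the silyl enol ether onto the alkyne ((Ph3P)AuCl/AgBF4 cat., CH2Cl2–MeOH, 40 °C) should then close ring B to the silyl ether of 15, (1R,3aR,6S,7R,7aR)-7-({[tert-butyl(dimethyl)silyl]oxy}methyl)-7-ethyl-1,3-dimethyl-6-phenyl-1,3a,5,6,7,7a-hexahydro-4H-inden-4-one F2, which under the conditions of step 8 gives 16.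

2. Step 9. The electron-poor, tetrasubstituted conjugated alkene may bind the cationic iridium centre too weakly for turnover, or hydrogen may be delivered without guidance by the hydroxymethyl group. The fallback removes the conjugation before hydrogenation; it sets out from 16 and comes back at 17. Ketalisation without double-bond shift (1,2-bis(trimethylsilyloxy)ethane, Me3SiOTf cat., CH2Cl2, −78 °C) should give the ethylene ketal of 16 as its O-trimethylsilyl ether F3, which K2CO3 in MeOH frees to the ethylene ketal of 16 F4. The now isolated, electron-richer C3=C3a alkene is hydrogenated under the same hydroxyl direction to the ethylene ketal of 17 F5, and aqueous HCl in acetone returns 17.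

3. Step 2. Enantiofacial discrimination may be poor, or conversion low at the temperature needed for selectivity, because the enal carries a β-aryl group in addition to the α-alkyl group. The fallback replaces catalyst control by classical resolution; it sets out from 4 and 5 and comes back at 9. The uncatalysed cycloaddition (toluene, 60 °C) followed by the reagents of steps 2 and 3 should lead through racemic 6 F6, racemic 7 F7 and racemic 8 F8 to racemic 9 F9. Esterification with (S)-O-methylmandelic acid (DCC, DMAP, CH2Cl2) gives the diastereomeric esters [(1R,6S)-1-ethyl-4-oxo-6-phenylcyclohex-2-en-1-yl]methyl (2S)-methoxy(phenyl)acetate F10 and its (1S,6R) diastereomer F11, which are separated by chromatography or crystallisation. K2CO3 in MeOH cleaves F10 to enantiopure 9.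

**Further compounds**

F1 | step 7 | tert-butyl{[(1R,2R,6S)-1-ethyl-2-[(2S)-pent-3-yn-2-yl]-6-phenyl-4-[(trimethylsilyl)oxy]cyclohex-3-en-1-yl]methoxy}dimethylsilane | CC[C@@]1(CO[Si](C)(C)C(C)(C)C)[C@H]([C@H](C)C#CC)C=C(O[Si](C)(C)C)C[C@H]1c1ccccc1
F2 | step 7 | (1R,3aR,6S,7R,7aR)-7-({[tert-butyl(dimethyl)silyl]oxy}methyl)-7-ethyl-1,3-dimethyl-6-phenyl-1,3a,5,6,7,7a-hexahydro-4H-inden-4-one | CC[C@@]1(CO[Si](C)(C)C(C)(C)C)[C@H]2[C@@H](C(=O)C[C@H]1c1ccccc1)C(C)=C[C@H]2C
F3 | step 9 | ethylene ketal of 16, O-trimethylsilyl ether | CC[C@@]1(CO[Si](C)(C)C)[C@H]2C(C3(OCCO3)C[C@H]1c1ccccc1)=C(C)C[C@H]2C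
F4 | step 9 | ethylene ketal of 16 | CC[C@@]1(CO)[C@H]2C(C3(OCCO3)C[C@H]1c1ccccc1)=C(C)C[C@H]2C
F5 | step 9 | ethylene ketal of 17 | CC[C@@]1(CO)[C@H]2[C@H](C3(OCCO3)C[C@H]1c1ccccc1)[C@H](C)C[C@H]2C
F6 | step 2 | racemic 6 | CC[C@@]1(C=O)[C@H](N(C)C)C=C(O[Si](C)(C)C(C)(C)C)C[C@H]1c1ccccc1.CC[C@]1(C=O)[C@@H](N(C)C)C=C(O[Si](C)(C)C(C)(C)C)C[C@@H]1c1ccccc1
F7 | step 2 | racemic 7 | CC[C@@]1(CO)[C@H](N(C)C)C=C(O[Si](C)(C)C(C)(C)C)C[C@H]1c1ccccc1.CC[C@]1(CO)[C@@H](N(C)C)C=C(O[Si](C)(C)C(C)(C)C)C[C@@H]1c1ccccc1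
F8 | step 2 | racemic 8 | CC[C@@]1(CO)[C@H](N(C)C)CC(=O)C[C@H]1c1ccccc1.CC[C@]1(CO)[C@@H](N(C)C)CC(=O)C[C@@H]1c1ccccc1
F9 | step 2 | racemic 9 | CC[C@@]1(CO)C=CC(=O)C[C@H]1c1ccccc1.CC[C@]1(CO)C=CC(=O)C[C@@H]1c1ccccc1
F10 | step 2 | [(1R,6S)-1-ethyl-4-oxo-6-phenylcyclohex-2-en-1-yl]methyl (2S)-methoxy(phenyl)acetate | CC[C@@]1(COC(=O)[C@@H](OC)c2ccccc2)C=CC(=O)C[C@H]1c1ccccc1
F11 | step 2 | [(1S,6R)-1-ethyl-4-oxo-6-phenylcyclohex-2-en-1-yl]methyl (2S)-methoxy(phenyl)acetate | CC[C@]1(COC(=O)[C@@H](OC)c2ccccc2)C=CC(=O)C[C@@H]1c1ccccc1
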